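**Retrosynthetic overview**
- Target ⇒ desilylation and Lacey–Dieckmann closure of a β-keto amide; the tetramic acid ring is made last, from a decalin β-keto thioester and O-silyl L-threonine methyl ester.
- Decalin β-keto thioester ⇒ decalin aldehyde + thioacetate (aldol, oxidation).
- Decalin aldehyde ⇒ all-E 2-methyl tetraenal by one intramolecular Diels–Alder reaction (IMDA) that closes ring A (cyclohexene) and ring B (cyclohexane) together and sets C1, C2, C4a and C8a (naphthalene numbering). The C6 methyl is axial in the target, against the tether's own preference, so the facial sense must come from a chiral catalyst (new step).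
- Tetraenal ⇒ Suzuki union of an (E)-alkenyl boronate (from (R)-citronellal, which supplies C6) with an (E,E,E)-iodotriene (from sorbaldehyde).
- Ring order: rings A and B together, then the pyrrolidine-2,4-dione.

Assumption: the sense of induction of the cationic oxazaborolidine is taken from the accepted formyl C–H···O binding model for 2-substituted enals, which leaves the Si face of the enal α-carbon open with the (R)-prolinol-derived catalyst; if experiment shows the opposite sense, the (S)-catalyst is used in the same way.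

**Route**

Step 1
Reactants: 1 (R)-citronellal [(3R)-3,7-dimethyloct-6-enal]
Product: 2 (4R)-4,8-dimethylnon-7-en-1-yne
Conditions: dimethyl (1-diazo-2-oxopropyl)phosphonate, K2CO3, MeOH, 0 °C → rt
Reagents that add atoms: dimethyl (1-diazo-2-oxopropyl)phosphonate, CC(=O)C(=[N+]=[N-])P(=O)(OC)OC
Why: Ohira–Bestmann (Seyferth–Gilbert) homologation turns the aldehyde into the terminal alkyne under mild base, and the methyl stereocentre (β to the carbonyl, later decalin C6) cannot epimerise.

Step 2
Reactants: 2 (4R)-4,8-dimethylnon-7-en-1-yne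
Product: 4 (4R)-4-methylhept-6-ynal, via ozonide 3 (not isolated)
Conditions: O3, CH2Cl2, −78 °C (Sudan Red 7B end point); then PPh3, −78 °C → rt
Reagents that add atoms: ozone, [O-][O+]=O
Why: Ozonolysis with reductive work-up cleaves the electron-rich trisubstituted alkene far faster than the terminal alkyne, so the isopropylidene end becomes the aldehyde without touching the stereocentre.

Step 3
Reactants: 4 (4R)-4-methylhept-6-ynal and 5 ethyl 2-(triphenyl-λ5-phosphanylidene)propanoate
Product: 6 ethyl (2E,6R)-2,6-dimethylnon-2-en-8-ynoate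
Conditions: CH2Cl2, rt
Reagents that add atoms: none
Why: Wittig olefination with the stabilised α-methyl ylide gives the (E)-trisubstituted enoate (typically >95:5), which fixes the dienophile geometry that later becomes the cis relation of the acyl group and H-8a.

Step 4
Reactants: 6 ethyl (2E,6R)-2,6-dimethylnon-2-en-8-ynoate
Product: 7 ethyl (2E,6R,8E)-2,6-dimethyl-9-(4,4,5,5-tetramethyl-1,3,2-dioxaborolan-2-yl)nona-2,8-dienoate
Conditions: pinacolborane, Cp2ZrHCl (10 mol%), Et3N (10 mol%), neat, 60 °C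
Reagents that add atoms: pinacolborane, CC1(C)OBOC1(C)C
Why: Zirconium-catalysed hydroboration of the terminal alkyne is a syn, anti-Markovnikov addition that gives only the (E)-alkenyl boronate and leaves the hindered enoate alone.

Step 5
Reactants: 8 sorbaldehyde [(2E,4E)-hexa-2,4-dienal]
Product: 9 (1E,3E,5E)-1-iodohepta-1,3,5-triene
Conditions: CHI3, CrCl2, THF/dioxane, 0 °C → rt, dark
Reagents that add atoms: iodoform, IC(I)I
Why: Takai olefination (gem-dichromium reagent from CHI3 and CrCl2) converts the aldehyde into the (E)-vinyl iodide with one-carbon extension while the E,E-diene is retained.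

Step 6
Reactants: 7 alkenyl boronate and 9 (1E,3E,5E)-1-iodohepta-1,3,5-triene
Product: 10 ethyl (2E,6R,8E,10E,12E,14E)-2,6-dimethylhexadeca-2,8,10,12,14-pentaenoate
Conditions: Pd(PPh3)4 (5 mol%), K3PO4, THF/H2O, rt → 40 °C, degassed, dark
Reagents that add atoms: none
Why: Suzuki–Miyaura coupling joins the two alkenyl partners with retention of both double-bond geometries, giving the all-E tetraene without any new stereochemical decision.

Step 7
Reactants: 10 tetraene ester
Product: 11 (2E,6R,8E,10E,12E,14E)-2,6-dimethylhexadeca-2,8,10,12,14-pentaen-1-ol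
Conditions: i-Bu2AlH, CH2Cl2, −78 °C; aq. KNaC4H4O6 work-up
Reagents that add atoms: none
Why: i-Bu2AlH reduces the α,β-unsaturated ester by 1,2-addition to the allylic alcohol at −78 °C without touching the tetraene.

Step 8
Reactants: 11 tetraene allylic alcohol
Product: 12 (2E,6R,8E,10E,12E,14E)-2,6-dimethylhexadeca-2,8,10,12,14-pentaenal
Conditions: MnO2, CH2Cl2, rt, dark
Reagents that add atoms: none
Why: MnO2 oxidises only the allylic alcohol, under neutral heterogeneous conditions that preserve the tetraene and the E-enal geometry.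

Step 9
Reactants: 12 (2E,6R,8E,10E,12E,14E)-2,6-dimethylhexadeca-2,8,10,12,14-pentaenal
Product: 13 (1R,2S,4aR,6R,8aS)-1,6-dimethyl-2-[(1E,3E)-penta-1,3-dien-1-yl]-1,2,4a,5,6,7,8,8a-octahydronaphthalene-1-carbaldehyde
Conditions: (R)-1-(2-methylphenyl)-3,3-diphenyltetrahydro-1H,3H-pyrrolo[1,2-c][1,3,2]oxazaborole (25 mol%), Tf2NH (20 mol%), CH2Cl2 (0.02 M), −78 → −40 °C
Reagents that add atoms: none
Why: Proposed new method: a catalyst-controlled, substrate-mismatched IMDA of a conjugated tetraenal — the N-protonated oxazaborolidine binds the s-trans 2-methyl enal of 12 (B–O coordination plus a formyl C–H···O contact) so that an aryl ring covers the C2 Re face, the C8–C11 diene therefore adds endo to the C2 Si/C3 Re face (bonds C3–C8 and C2–C11), which closes rings A and B as the trans-decalin, sets decalin C1, C2, C4a and C8a as 1R,2S,4aR,8aS and forces the tether chair with the C6 methyl axial against its roughly 1 kcal/mol equatorial preference (the preference that gives the opposite ring configuration under achiral Lewis acids), and a catalyst bias of about 2 kcal/mol at −78 °C should outweigh it; closest known reaction type: chiral boron Lewis acid (oxazaborolidinium or acyloxyborane) catalysed enantioselective IMDA of achiral 2-methyl trienals, and Et2AlCl-promoted substrate-controlled IMDA of citronellal-derived trienals.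

Step 10
Reactants: 13 decalin aldehyde and 14 S-tert-butyl ethanethioate
Product: 16 S-tert-butyl 3-[(1R,2S,4aR,6R,8aS)-1,6-dimethyl-2-[(1E,3E)-penta-1,3-dien-1-yl]-1,2,4a,5,6,7,8,8a-octahydronaphthalen-1-yl]-3-hydroxypropanethioate (both C3 epimers), via lithium thioester enolate 15 (not isolated)
Conditions: LiN(i-Pr)2, THF, −78 °C; then 13; aq. NH4Cl
Reagents that add atoms: none
Why: Aldol addition of the preformed lithium thioester enolate to the non-enolisable neopentyl aldehyde forms the C–C bond of the future β-dicarbonyl, the new carbinol centre being inconsequential because it is oxidised next.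

Step 11
Reactants: 16 β-hydroxy thioester
Product: 17 S-tert-butyl 3-[(1R,2S,4aR,6R,8aS)-1,6-dimethyl-2-[(1E,3E)-penta-1,3-dien-1-yl]-1,2,4a,5,6,7,8,8a-octahydronaphthalen-1-yl]-3-oxopropanethioate
Conditions: Dess–Martin periodinane, CH2Cl2, rt
Reagents that add atoms: none
Why: Dess–Martin oxidation converts the β-hydroxy thioester to the β-keto thioester under near-neutral conditions that avoid retro-aldol cleavage and leave the alkenes alone.

Step 12
Reactants: 18 methyl L-threoninate hydrochloride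
Product: 19 methyl (2S,3R)-2-amino-3-[(tert-butyldimethylsilyl)oxy]butanoate
Conditions: TBSCl, imidazole, CH2Cl2, rt
Reagents that add atoms: tert-butyldimethylsilyl chloride, CC(C)(C)[Si](C)(C)Cl
Why: Silylation of the secondary hydroxyl (any N–Si bond is hydrolysed on work-up) masks the β-hydroxyl against elimination in the later base step, and both L-threonine stereocentres (2S,3R) are carried through unchanged.

Step 13
Reactants: 17 decalin β-keto thioester and 19 O-silyl threonine ester
Product: 20 methyl (2S,3R)-3-[(tert-butyldimethylsilyl)oxy]-2-{3-[(1R,2S,4aR,6R,8aS)-1,6-dimethyl-2-[(1E,3E)-penta-1,3-dien-1-yl]-1,2,4a,5,6,7,8,8a-octahydronaphthalen-1-yl]-3-oxopropanamido}butanoate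
Conditions: CF3CO2Ag, Et3N, THF, 0 °C → rt, dark
Reagents that add atoms: none
Why: Silver-promoted aminolysis of the tert-butyl thioester (thiophilic activation) forms the β-keto amide at 0 °C under conditions too mild to epimerise the amino ester.

Step 14
Reactants: 20 β-keto amide
Product: 21 (5S)-5-[(1R)-1-[(tert-butyldimethylsilyl)oxy]ethyl]-3-{[(1R,2S,4aR,6R,8aS)-1,6-dimethyl-2-[(1E,3E)-penta-1,3-dien-1-yl]-1,2,4a,5,6,7,8,8a-octahydronaphthalen-1-yl]carbonyl}-4-hydroxy-1,5-dihydro-2H-pyrrol-2-one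
Conditions: KOt-Bu, t-BuOH/THF, rt, 20 min; aq. KHSO4
Reagents that add atoms: none
Why: Lacey–Dieckmann cyclisation, in which the β-keto amide enolate attacks the methyl ester to close the pyrrolidine-2,4-dione, and brief exposure to base keeps C5 (S, from L-threonine) intact because the product is at once stored as its unreactive tetramate anion.

Step 15
Reactants: 21 O-silyl tetramic acid
Product: 22 (5S)-3-{[(1R,2S,4aR,6R,8aS)-1,6-dimethyl-2-[(1E,3E)-penta-1,3-dien-1-yl]-1,2,4a,5,6,7,8,8a-octahydronaphthalen-1-yl]carbonyl}-4-hydroxy-5-[(1R)-1-hydroxyethyl]-1,5-dihydro-2H-pyrrol-2-one (CNP0298257.2)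
Conditions: HF·pyridine, pyridine/THF, 0 °C → rt
Reagents that add atoms: none
Why: Fluoride-mediated Si–O cleavage with buffered HF·pyridine frees the secondary alcohol without disturbing the diene, the ring alkene or the acyl tetramic acid, giving the target.

**Compound list**
1 | (R)-citronellal, (3R)-3,7-dimethyloct-6-enal | O=CC[C@H](C)CCC=C(C)C | starting material
2 | (4R)-4,8-dimethylnon-7-en-1-yne | C#CC[C@H](C)CCC=C(C)C | intermediate
3 | 5,5-dimethyl-3-[(3R)-3-methylhex-5-yn-1-yl]-1,2,4-trioxolane (ozonide, both epimers at the ring carbon) | C#CC[C@H](C)CCC1OOC(C)(C)O1 | intermediate (not isolated)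
4 | (4R)-4-methylhept-6-ynal | C#CC[C@H](C)CCC=O | intermediate
5 | ethyl 2-(triphenyl-λ5-phosphanylidene)propanoate | CCOC(=O)C(C)=P(c1ccccc1)(c1ccccc1)c1ccccc1 | starting material
6 | ethyl (2E,6R)-2,6-dimethylnon-2-en-8-ynoate | C#CC[C@H](C)CC/C=C(\C)C(=O)OCC | intermediate
7 | ethyl (2E,6R,8E)-2,6-dimethyl-9-(4,4,5,5-tetramethyl-1,3,2-dioxaborolan-2-yl)nona-2,8-dienoate | CC1(C)OB(/C=C/C[C@H](C)CC/C=C(\C)C(=O)OCC)OC1(C)C | intermediate
8 | sorbaldehyde, (2E,4E)-hexa-2,4-dienal | C/C=C/C=C/C=O | starting material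
9 | (1E,3E,5E)-1-iodohepta-1,3,5-triene | C/C=C/C=C/C=C/I | intermediate
10 | ethyl (2E,6R,8E,10E,12E,14E)-2,6-dimethylhexadeca-2,8,10,12,14-pentaenoate | C/C=C/C=C/C=C/C=C/C[C@H](C)CC/C=C(\C)C(=O)OCC | intermediate
11 | (2E,6R,8E,10E,12E,14E)-2,6-dimethylhexadeca-2,8,10,12,14-pentaen-1-ol | C/C=C/C=C/C=C/C=C/C[C@H](C)CC/C=C(\C)CO | intermediate
12 | (2E,6R,8E,10E,12E,14E)-2,6-dimethylhexadeca-2,8,10,12,14-pentaenal | C/C=C/C=C/C=C/C=C/C[C@H](C)CC/C=C(\C)C=O | intermediate
13 | (1R,2S,4aR,6R,8aS)-1,6-dimethyl-2-[(1E,3E)-penta-1,3-dien-1-yl]-1,2,4a,5,6,7,8,8a-octahydronaphthalene-1-carbaldehyde | C/C=C/C=C/[C@H]1C=C[C@H]2C[C@H](C)CC[C@@H]2[C@@]1(C)C=O | intermediate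
14 | S-tert-butyl ethanethioate | CC(=O)SC(C)(C)C | starting material
15 | lithium 1-(tert-butylsulfanyl)ethen-1-olate | [Li+].C=C([O-])SC(C)(C)C | intermediate (not isolated)
16 | S-tert-butyl 3-[(1R,2S,4aR,6R,8aS)-1,6-dimethyl-2-[(1E,3E)-penta-1,3-dien-1-yl]-1,2,4a,5,6,7,8,8a-octahydronaphthalen-1-yl]-3-hydroxypropanethioate (both C3 epimers) | C/C=C/C=C/[C@H]1C=C[C@H]2C[C@H](C)CC[C@@H]2[C@@]1(C)C(O)CC(=O)SC(C)(C)C | intermediate
17 | S-tert-butyl 3-[(1R,2S,4aR,6R,8aS)-1,6-dimethyl-2-[(1E,3E)-penta-1,3-dien-1-yl]-1,2,4a,5,6,7,8,8a-octahydronaphthalen-1-yl]-3-oxopropanethioate | C/C=C/C=C/[C@H]1C=C[C@H]2C[C@H](C)CC[C@@H]2[C@@]1(C)C(=O)CC(=O)SC(C)(C)C | intermediate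
18 | methyl L-threoninate hydrochloride | Cl.N[C@@H]([C@@H](C)O)C(=O)OC | starting material
19 | methyl (2S,3R)-2-amino-3-[(tert-butyldimethylsilyl)oxy]butanoate | N[C@@H]([C@@H](C)O[Si](C)(C)C(C)(C)C)C(=O)OC | intermediate
20 | methyl (2S,3R)-3-[(tert-butyldimethylsilyl)oxy]-2-{3-[(1R,2S,4aR,6R,8aS)-1,6-dimethyl-2-[(1E,3E)-penta-1,3-dien-1-yl]-1,2,4a,5,6,7,8,8a-octahydronaphthalen-1-yl]-3-oxopropanamido}butanoate | C/C=C/C=C/[C@H]1C=C[C@H]2C[C@H](C)CC[C@@H]2[C@@]1(C)C(=O)CC(=O)N[C@@H]([C@@H](C)O[Si](C)(C)C(C)(C)C)C(=O)OC | intermediate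
21 | (5S)-5-[(1R)-1-[(tert-butyldimethylsilyl)oxy]ethyl]-3-{[(1R,2S,4aR,6R,8aS)-1,6-dimethyl-2-[(1E,3E)-penta-1,3-dien-1-yl]-1,2,4a,5,6,7,8,8a-octahydronaphthalen-1-yl]carbonyl}-4-hydroxy-1,5-dihydro-2H-pyrrol-2-one | C/C=C/C=C/[C@H]1C=C[C@H]2C[C@H](C)CC[C@@H]2[C@@]1(C)C(=O)C1=C(O)[C@H]([C@@H](C)O[Si](C)(C)C(C)(C)C)NC1=O | intermediate
22 | (5S)-3-{[(1R,2S,4aR,6R,8aS)-1,6-dimethyl-2-[(1E,3E)-penta-1,3-dien-1-yl]-1,2,4a,5,6,7,8,8a-octahydronaphthalen-1-yl]carbonyl}-4-hydroxy-5-[(1R)-1-hydroxyethyl]-1,5-dihydro-2H-pyrrol-2-one | C/C=C/C=C/[C@H]1C=C[C@H]2C[C@H](C)CC[C@@H]2[C@@]1(C)C(=O)C1=C(O)[C@H]([C@@H](C)O)NC1=O | target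

**Step count and risks**

Total steps: 15. Longest linear sequence: 13 steps from 1 (steps 1–4, 6–11, 13–15); steps 5 and 12 make the two side fragments.

Three steps most likely to fail:

Step 9 (the proposed new step). The catalyst may not fully override the tether's equatorial-methyl preference, giving 13 mixed with its ring-diastereomer of opposite configuration at C1, C2, C4a and C8a. With about 2 kcal/mol of catalyst bias against about 1 kcal/mol of tether bias, a ratio near 4:1 to 10:1 at −78 °C is the realistic expectation, and the isomers are separable as aldehydes. The cationic Lewis acid could also oligomerise the tetraene. The fallback uses only known chemistry, sets out from 12 and comes back at 17. It gives up catalyst control and moves the cyclisation to the β-keto thioester stage, where thermal IMDA of such polyenes is established. Aldehyde 12 is added to enolate 15 (made from 14 with LiN(i-Pr)2) to give the linear aldol S-tert-butyl (4E,8R,10E,12E,14E,16E)-3-hydroxy-4,8-dimethyloctadeca-4,10,12,14,16-pentaenethioate F1. Dess–Martin oxidation then gives the linear β-keto thioester S-tert-butyl (4E,8R,10E,12E,14E,16E)-4,8-dimethyl-3-oxooctadeca-4,10,12,14,16-pentaenethioate F2. Heating F2 in degassed toluene with BHT at 90–110 °C gives the cycloadducts. At that temperature a 1 kcal/mol facial bias is only about 4:1, so 17 is expected as roughly one fifth of the trans-fused material and is isolated by preparative HPLC; this is low-yielding but needs no new reactivity, and the route resumes at step 13.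

Step 6. Iodotriene 9 is light- and acid-sensitive and may decompose or lose E-purity before or during coupling. The fallback sets out from 6 and 8 and comes back at 10; it reverses the polarity so that the triene is carried as a robust stannane. Hydrozirconation of 6 with stoichiometric Cp2ZrHCl (THF, rt) gives the alkenylzirconocene chloride [(1E,4R,7E)-9-ethoxy-4,8-dimethyl-9-oxonona-1,7-dien-1-yl]chloridobis(cyclopentadienyl)zirconium F3 (not isolated). Iodinolysis (I2, 0 °C) gives the vinyl iodide ethyl (2E,6R,8E)-9-iodo-2,6-dimethylnona-2,8-dienoate F4. In parallel, 8 is olefinated with Bu3SnCHBr2, CrCl2 and LiI to the stannane tributyl[(1E,3E,5E)-hepta-1,3,5-trien-1-yl]stannane F5. Stille coupling of F4 with F5 (Pd2(dba)3, AsPh3, DMF, rt) gives 10.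

Step 14. Ring closure of the secondary (N–H) amide can be slow, which leaves time for C5 epimerisation or β-elimination of the silyloxy group. The fallback sets out from 17 and 19 and comes back at 22; it uses a tertiary amide, which populates the reactive rotamer and cyclises under milder base. Reductive amination of 19 with 2,4-dimethoxybenzaldehyde (NaBH(OAc)3) proceeds through the imine methyl (2S,3R)-3-[(tert-butyldimethylsilyl)oxy]-2-{[(E)-(2,4-dimethoxyphenyl)methylidene]amino}butanoate F6 (not isolated) to the N-benzyl amino ester methyl (2S,3R)-3-[(tert-butyldimethylsilyl)oxy]-2-{[(2,4-dimethoxyphenyl)methyl]amino}butanoate F7. Silver-promoted aminolysis of 17 with F7 (CF3CO2Ag, Et3N) gives the tertiary β-keto amide F8. NaOMe in MeOH at rt closes it to the N-protected tetramic acid F9. TFA/anisole in CH2Cl2 then removes the 2,4-dimethoxybenzyl group and the silyl ether together to give 22.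

**Further compounds**
F1 | step 9 | S-tert-butyl (4E,8R,10E,12E,14E,16E)-3-hydroxy-4,8-dimethyloctadeca-4,10,12,14,16-pentaenethioate (both C3 epimers) | C/C=C/C=C/C=C/C=C/C[C@H](C)CC/C=C(\C)C(O)CC(=O)SC(C)(C)C
F2 | step 9 | S-tert-butyl (4E,8R,10E,12E,14E,16E)-4,8-dimethyl-3-oxooctadeca-4,10,12,14,16-pentaenethioate | C/C=C/C=C/C=C/C=C/C[C@H](C)CC/C=C(\C)C(=O)CC(=O)SC(C)(C)C
F3 | step 6 | [(1E,4R,7E)-9-ethoxy-4,8-dimethyl-9-oxonona-1,7-dien-1-yl]chloridobis(cyclopentadienyl)zirconium (cyclopentadienyl rings written σ-bonded) | Cl[Zr](/C=C/C[C@H](C)CC/C=C(\C)C(=O)OCC)(C1C=CC=C1)C1C=CC=C1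
F4 | step 6 | ethyl (2E,6R,8E)-9-iodo-2,6-dimethylnona-2,8-dienoate | I/C=C/C[C@H](C)CC/C=C(\C)C(=O)OCC
F5 | step 6 | tributyl[(1E,3E,5E)-hepta-1,3,5-trien-1-yl]stannane | C/C=C/C=C/C=C/[Sn](CCCC)(CCCC)CCCC
F6 | step 14 | methyl (2S,3R)-3-[(tert-butyldimethylsilyl)oxy]-2-{[(E)-(2,4-dimethoxyphenyl)methylidene]amino}butanoate | COc1ccc(/C=N/[C@@H]([C@@H](C)O[Si](C)(C)C(C)(C)C)C(=O)OC)c(OC)c1
F7 | step 14 | methyl (2S,3R)-3-[(tert-butyldimethylsilyl)oxy]-2-{[(2,4-dimethoxyphenyl)methyl]amino}butanoate | COc1ccc(CN[C@@H]([C@@H](C)O[Si](C)(C)C(C)(C)C)C(=O)OC)c(OC)c1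
F8 | step 14 | methyl (2S,3R)-3-[(tert-butyldimethylsilyl)oxy]-2-{[(2,4-dimethoxyphenyl)methyl]{3-[(1R,2S,4aR,6R,8aS)-1,6-dimethyl-2-[(1E,3E)-penta-1,3-dien-1-yl]-1,2,4a,5,6,7,8,8a-octahydronaphthalen-1-yl]-3-oxopropanoyl}amino}butanoate | C/C=C/C=C/[C@H]1C=C[C@H]2C[C@H](C)CC[C@@H]2[C@@]1(C)C(=O)CC(=O)N(Cc1ccc(OC)cc1OC)[C@@H]([C@@H](C)O[Si](C)(C)C(C)(C)C)C(=O)OC
F9 | step 14 | (5S)-5-[(1R)-1-[(tert-butyldimethylsilyl)oxy]ethyl]-1-[(2,4-dimethoxyphenyl)methyl]-3-{[(1R,2S,4aR,6R,8aS)-1,6-dimethyl-2-[(1E,3E)-penta-1,3-dien-1-yl]-1,2,4a,5,6,7,8,8a-octahydronaphthalen-1-yl]carbonyl}-4-hydroxy-1,5-dihydro-2H-pyrrol-2-one | C/C=C/C=C/[C@H]1C=C[C@H]2C[C@H](C)CC[C@@H]2[C@@]1(C)C(=O)C1=C(O)[C@H]([C@@H](C)O[Si](C)(C)C(C)(C)C)N(Cc2ccc(OC)cc2OC)C1=O
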